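Retrosynthesis: the two S–O bonds of the ring B sulfates and all ether protecting groups come off first; the pyranone ring is then cut at O1–C2 and at C2–C3, and last the CH2–O bond of a phenacyl ester.
Enabling feature: C3 carries an oxygen and its neighbour C2 carries the ring B aryl group, so O3 and C2 can be read as the alkoxy oxygen and the acyl carbon of a 2-hydroxyphenacyl benzoate. Moving the aroyl group from O3 to the ketone α-carbon makes C2–C3 with O3 already in place, and the ring A phenol then closes O1–C2.
Forward: a ring A bromoketone (from 2,4,6-trihydroxyacetophenone) and a ring B acid (from protocatechuic acid) are joined as the ester; the pyranone ring, the only ring built, forms in the key step; 3-O-benzylation, deallylation, bis-sulfation and hydrogenolysis follow.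
Stereochemistry: the target has no stereocentre; the carbinol centres of the two transient intermediates of the key step vanish on dehydration.

Key step: step 6

Assumption: the aryl sulfate monoesters are drawn and counted as free hydrogen sulfates, as in the target structure. At the bench compound 13 would be carried as its disodium salt and the acid form of 14 released only at the end on a cold H+ resin, since free aryl hydrogen sulfates hydrolyse on standing.

Step 1
Reactants: 1 2,4,6-trihydroxyacetophenone
Product: 2 1-[2-hydroxy-4,6-bis(benzyloxy)phenyl]ethanone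
Conditions: BnBr (2.05 equiv), K2CO3 (2.2 equiv), DMF, rt
Reagents that add atoms: benzyl bromide, BrCc1ccccc1
Why: Williamson etherification should take the 4-OH and one of the two equivalent ortho-OH groups, while the remaining ortho-OH, hydrogen-bonded to the ketone, is the least nucleophilic and should stay free with two equivalents of halide.

Step 2
Reactants: 2 1-[2-hydroxy-4,6-bis(benzyloxy)phenyl]ethanone
Product: 3 2-bromo-1-[2-hydroxy-4,6-bis(benzyloxy)phenyl]ethanone
Conditions: CuBr2 (2.0 equiv), EtOAc/CHCl3 1:1, reflux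
Reagents that add atoms: copper dibromide, Br[Cu]Br
Why: Heterogeneous α-bromination of an aryl methyl ketone by CuBr2 acts on the enol of the side chain and is the standard way to brominate hydroxyacetophenones without touching the ring; HBr leaves with the refluxing solvent, so the benzyl ethers should hold.

Step 3
Reactants: 4 protocatechuic acid (3,4-dihydroxybenzoic acid)
Product: 5 allyl 3,4-bis(allyloxy)benzoate
Conditions: allyl bromide (3.5 equiv), K2CO3 (4 equiv), DMF, 60 °C
Reagents that add atoms: allyl bromide, C=CCBr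
Why: Exhaustive Williamson alkylation of both phenols and the carboxylate with a reactive allylic halide is routine for hydroxybenzoic acids.

Step 4
Reactants: 5 allyl 3,4-bis(allyloxy)benzoate
Product: 6 3,4-bis(allyloxy)benzoic acid
Conditions: NaOH (2 M aq), THF/MeOH, 60 °C; then 1 M HCl to pH 2
Reagents that add atoms: sodium hydroxide, [Na+].[OH-]
Why: Saponification cleaves only the ester, since allyl aryl ethers are inert to aqueous hydroxide.

Step 5
Reactants: 3 2-bromo-1-[2-hydroxy-4,6-bis(benzyloxy)phenyl]ethanone; 6 3,4-bis(allyloxy)benzoic acid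
Product: 7 2-[2-hydroxy-4,6-bis(benzyloxy)phenyl]-2-oxoethyl 3,4-bis(allyloxy)benzoate
Conditions: 6 (1.05 equiv), KHCO3 (1.1 equiv), DMF, rt; then 3, 0 °C to rt
Reagents that add atoms: none
Why: SN2 displacement of the activated α-bromoketone by a preformed carboxylate gives the phenacyl ester; carboxylate and hydrogencarbonate are too weakly basic to ionise the chelated phenol, which should hold back intramolecular O-alkylation to the benzofuran-3-one.

Step 6
Reactants: 7 2-[2-hydroxy-4,6-bis(benzyloxy)phenyl]-2-oxoethyl 3,4-bis(allyloxy)benzoate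
Product: 10 5,7-bis(benzyloxy)-3-hydroxy-2-[3,4-bis(allyloxy)phenyl]-4H-chromen-4-one, via hydroxy diketone 8 (not isolated), via cyclic hemiketal 9 (not isolated)
Conditions: LiN(SiMe3)2 (3.5 equiv), THF, −78 to 0 °C; AcOH quench, evaporate; AcOH, 80 °C
Reagents that add atoms: none
Why: Excess LiN(SiMe3)2 removes the phenol proton and one CH2 proton, and the enolate carbon adds to the carbonyl of its own aroyloxy group through an oxiranyl alkoxide (or after aroyl transfer to the phenoxide and a second, six-centre transfer to carbon), giving the 2-hydroxy-1,3-diketone 8 with C2–C3 made and O3 untouched. The closest known reaction types are the Baker–Venkataraman rearrangement and the base-induced 1,2-acyl shift of α-acyloxy ketone enolates, an established entry to flavonols from 2-hydroxyphenacyl benzoates. In warm acetic acid the phenol adds to the aroyl carbonyl in a 6-exo-trig closure to hemiketal 9, which loses water across C2–C3 to give the enolised aromatic pyranone 10 and so forms O1–C2. No stereocentre survives, because the carbinol carbon of 8 and both sp3 centres of 9 become sp2. The selectivity needed is C-acylation over 5-exo-tet displacement of the carboxylate by the phenoxide; complete enolisation at −78 °C secures it because an enolate carbon is no longer electrophilic, lithium chelation holds ketone and ester together, the aroyl group has no α-hydrogen so only one enolate can form, and deprotonation of the product diketone makes the shift irreversible. Benzyl and allyl ethers should tolerate the amide base at low temperature and acetic acid free of mineral acid, which also spares the acid-sensitive 5-O-benzyl group.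

Step 7
Reactants: 10 5,7-bis(benzyloxy)-3-hydroxy-2-[3,4-bis(allyloxy)phenyl]-4H-chromen-4-one
Product: 11 3,5,7-tris(benzyloxy)-2-[3,4-bis(allyloxy)phenyl]-4H-chromen-4-one
Conditions: BnBr (1.3 equiv), K2CO3, DMF, 40 °C
Reagents that add atoms: benzyl bromide, BrCc1ccccc1
Why: Williamson etherification of the acidic flavonol 3-OH, the only free hydroxyl, masks it before the sulfation, which would otherwise also esterify this position.

Step 8
Reactants: 11 3,5,7-tris(benzyloxy)-2-[3,4-bis(allyloxy)phenyl]-4H-chromen-4-one
Product: 12 3,5,7-tris(benzyloxy)-2-(3,4-dihydroxyphenyl)-4H-chromen-4-one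
Conditions: Pd(PPh3)4 (5 mol %), morpholine (6 equiv), THF, rt, argon
Reagents that add atoms: none
Why: In this Tsuji–Trost deallylation zerovalent palladium ionises each aryl allyl ether to a π-allyl complex that morpholine intercepts, while benzyl ethers and the chromenone are inert.

Step 9
Reactants: 12 3,5,7-tris(benzyloxy)-2-(3,4-dihydroxyphenyl)-4H-chromen-4-one
Product: 13 3,5,7-tris(benzyloxy)-2-[3,4-bis(sulfooxy)phenyl]-4H-chromen-4-one
Conditions: SO3·pyridine (10 equiv), pyridine/DMF, 60 °C; aq NaHCO3, C18 chromatography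
Reagents that add atoms: sulfur trioxide–pyridine complex, O=S(=O)([O-])[n+]1ccccc1
Why: O-Sulfonation of phenols by an amine–SO3 complex can only reach the two catechol hydroxyls; a large excess of reagent and heat should push the slower second esterification next to the first anionic sulfate.

Step 10
Reactants: 13 3,5,7-tris(benzyloxy)-2-[3,4-bis(sulfooxy)phenyl]-4H-chromen-4-one
Product: 14 3,5,7-trihydroxy-2-[3,4-bis(sulfooxy)phenyl]-4H-chromen-4-one (quercetin 3',4'-bis(hydrogen sulfate), the target)
Conditions: H2 (1 atm), 10% Pd/C, MeOH/H2O, rt; then Dowex 50W (H+ form), 0 °C, freeze-drying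
Reagents that add atoms: none
Why: Catalytic hydrogenolysis cleaves the three benzyl aryl ethers, whereas aryl sulfate monoesters and the C2=C3 bond of the flavonol are not reduced at ambient pressure; pyridine is removed beforehand because it retards O-benzyl cleavage on palladium.

Compound list
1 | 2,4,6-trihydroxyacetophenone | CC(=O)c1c(O)cc(O)cc1O | starting material
2 | 1-[2-hydroxy-4,6-bis(benzyloxy)phenyl]ethanone | CC(=O)c1c(O)cc(OCc2ccccc2)cc1OCc1ccccc1 | intermediate
3 | 2-bromo-1-[2-hydroxy-4,6-bis(benzyloxy)phenyl]ethanone | O=C(CBr)c1c(O)cc(OCc2ccccc2)cc1OCc1ccccc1 | intermediate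
4 | protocatechuic acid (3,4-dihydroxybenzoic acid) | OC(=O)c1ccc(O)c(O)c1 | starting material
5 | allyl 3,4-bis(allyloxy)benzoate | C=CCOC(=O)c1ccc(OCC=C)c(OCC=C)c1 | intermediate
6 | 3,4-bis(allyloxy)benzoic acid | OC(=O)c1ccc(OCC=C)c(OCC=C)c1 | intermediate
7 | 2-[2-hydroxy-4,6-bis(benzyloxy)phenyl]-2-oxoethyl 3,4-bis(allyloxy)benzoate | O=C(COC(=O)c1ccc(OCC=C)c(OCC=C)c1)c1c(O)cc(OCc2ccccc2)cc1OCc1ccccc1 | intermediate
8 | 1-[2-hydroxy-4,6-bis(benzyloxy)phenyl]-2-hydroxy-3-[3,4-bis(allyloxy)phenyl]propane-1,3-dione (racemic, not isolated) | O=C(C(O)C(=O)c1ccc(OCC=C)c(OCC=C)c1)c1c(O)cc(OCc2ccccc2)cc1OCc1ccccc1 | intermediate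
9 | 5,7-bis(benzyloxy)-2,3-dihydroxy-2-[3,4-bis(allyloxy)phenyl]chroman-4-one (racemic mixture of diastereomers, not isolated) | O=C1C(O)C(O)(c2ccc(OCC=C)c(OCC=C)c2)Oc2cc(OCc3ccccc3)cc(OCc3ccccc3)c21 | intermediate
10 | 5,7-bis(benzyloxy)-3-hydroxy-2-[3,4-bis(allyloxy)phenyl]-4H-chromen-4-one | O=c1c(O)c(-c2ccc(OCC=C)c(OCC=C)c2)oc2cc(OCc3ccccc3)cc(OCc3ccccc3)c12 | intermediate
11 | 3,5,7-tris(benzyloxy)-2-[3,4-bis(allyloxy)phenyl]-4H-chromen-4-one | O=c1c(OCc2ccccc2)c(-c2ccc(OCC=C)c(OCC=C)c2)oc2cc(OCc3ccccc3)cc(OCc3ccccc3)c12 | intermediate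
12 | 3,5,7-tris(benzyloxy)-2-(3,4-dihydroxyphenyl)-4H-chromen-4-one | O=c1c(OCc2ccccc2)c(-c2ccc(O)c(O)c2)oc2cc(OCc3ccccc3)cc(OCc3ccccc3)c12 | intermediate
13 | 3,5,7-tris(benzyloxy)-2-[3,4-bis(sulfooxy)phenyl]-4H-chromen-4-one | O=c1c(OCc2ccccc2)c(-c2ccc(OS(=O)(=O)O)c(OS(=O)(=O)O)c2)oc2cc(OCc3ccccc3)cc(OCc3ccccc3)c12 | intermediate
14 | 3,5,7-trihydroxy-2-[3,4-bis(sulfooxy)phenyl]-4H-chromen-4-one | O=c1c(O)c(-c2ccc(OS(=O)(=O)O)c(OS(=O)(=O)O)c2)oc2cc(O)cc(O)c12 | target

Total step count: 10. Longest linear sequence: 8 steps (steps 1, 2, 5, 6, 7, 8, 9, 10 from compound 1; equally steps 3, 4, 5, 6, 7, 8, 9, 10 from compound 4).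

Steps most likely to fail

1. Step 6. The dianion may close by intramolecular O-alkylation with loss of the carboxylate, or the aroyl group may travel only as far as the phenol oxygen and stall there, so that C2–C3 is not formed. The fallback sets out from compounds 2 and 6 and builds the C2–C3 bond and the 3-oxygen separately. Steglich esterification (EDC·HCl, DMAP, CH2Cl2) should give 2-acetyl-3,5-bis(benzyloxy)phenyl 3,4-bis(allyloxy)benzoate F1. A classical Baker–Venkataraman rearrangement (KOH, pyridine, 50 °C) should turn it into 1-[2-hydroxy-4,6-bis(benzyloxy)phenyl]-3-[3,4-bis(allyloxy)phenyl]propane-1,3-dione F2. Cyclodehydration (TsOH·H2O, toluene, 90 °C) should then give 5,7-bis(benzyloxy)-2-[3,4-bis(allyloxy)phenyl]-4H-chromen-4-one F3. Lithiation at C3 (LiN(iPr)2, THF, −78 °C) and trapping with B(OMe)3 should give dimethyl {5,7-bis(benzyloxy)-2-[3,4-bis(allyloxy)phenyl]-4-oxo-4H-chromen-3-yl}boronate F4, which is not isolated but oxidised in the same flask with H2O2/AcOH. The fallback returns to the route at compound 10.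

2. Step 9. The second sulfation next to the first, already anionic, sulfate may remain incomplete, and sulfate may be lost by hydrolysis during isolation of the polar salt. The fallback sets out from compound 12 and installs both sulfates as neutral diesters. Treatment with 2,2,2-trichloroethyl chlorosulfate, Et3N and DMAP in THF at 0 °C, with the chlorosulfate in excess so that the second esterification outruns closure to a cyclic sulfate, should give 3,5,7-tris(benzyloxy)-2-{3,4-bis[(2,2,2-trichloroethoxy)sulfonyloxy]phenyl}-4H-chromen-4-one F5, which can be purified on silica. Reductive removal of the trichloroethyl groups with Zn dust and HCO2NH4 in MeOH at rt returns to the route at compound 13.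

3. Step 2. Bromination of the electron-rich ring A, or a second bromination of the methyl group, may compete with monobromination of the side chain. The fallback sets out from compound 2 and fixes the enol before the halogen is added. TMSOTf and Et3N in CH2Cl2 at 0 °C should give 1-[2-(trimethylsilyloxy)-4,6-bis(benzyloxy)phenyl]-1-(trimethylsilyloxy)ethene F6, whose enol silane should react with NBS in THF at −78 °C much faster than the ring. Dilute aqueous acid on work-up frees the phenol, and the fallback returns to the route at compound 3.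

Further compounds
F1 | step 6 | 2-acetyl-3,5-bis(benzyloxy)phenyl 3,4-bis(allyloxy)benzoate | CC(=O)c1c(OC(=O)c2ccc(OCC=C)c(OCC=C)c2)cc(OCc2ccccc2)cc1OCc1ccccc1
F2 | step 6 | 1-[2-hydroxy-4,6-bis(benzyloxy)phenyl]-3-[3,4-bis(allyloxy)phenyl]propane-1,3-dione | O=C(CC(=O)c1ccc(OCC=C)c(OCC=C)c1)c1c(O)cc(OCc2ccccc2)cc1OCc1ccccc1
F3 | step 6 | 5,7-bis(benzyloxy)-2-[3,4-bis(allyloxy)phenyl]-4H-chromen-4-one | O=c1cc(-c2ccc(OCC=C)c(OCC=C)c2)oc2cc(OCc3ccccc3)cc(OCc3ccccc3)c12
F4 | step 6 | dimethyl {5,7-bis(benzyloxy)-2-[3,4-bis(allyloxy)phenyl]-4-oxo-4H-chromen-3-yl}boronate | COB(OC)c1c(-c2ccc(OCC=C)c(OCC=C)c2)oc2cc(OCc3ccccc3)cc(OCc3ccccc3)c2c1=O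
F5 | step 9 | 3,5,7-tris(benzyloxy)-2-{3,4-bis[(2,2,2-trichloroethoxy)sulfonyloxy]phenyl}-4H-chromen-4-one | O=c1c(OCc2ccccc2)c(-c2ccc(OS(=O)(=O)OCC(Cl)(Cl)Cl)c(OS(=O)(=O)OCC(Cl)(Cl)Cl)c2)oc2cc(OCc3ccccc3)cc(OCc3ccccc3)c12
F6 | step 2 | 1-[2-(trimethylsilyloxy)-4,6-bis(benzyloxy)phenyl]-1-(trimethylsilyloxy)ethene | C=C(O[Si](C)(C)C)c1c(O[Si](C)(C)C)cc(OCc2ccccc2)cc1OCc1ccccc1
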